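**Retrosynthetic overview**

1. Feature: with the target carbocycle numbered C1 (aryl methine), C2=C3 (C3 bears CH3), C4, C5, C6 (quaternary: CH3 and the Z-styryl group CαH=CβH–Ar), the atoms C3=C2–C1–C6–Cα=Cβ are a hexa-1,5-diene whose middle σ bond C1–C6 joins the two stereocentres.
2. Last disconnection: C3–CH3 (Suzuki methylation of the C3 enol triflate). Key disconnection: retro-[3,3] across C1–C6, back to the potassium alkoxide of a 1-[(E)-styryl]-2-aryl-4-methylcyclohex-3-en-1-ol with aryl cis to OH; its ring bond from carbinol carbon to aryl methine is the one that breaks.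
3. The cyclohexenol: E-styryl arm by Heck arylation of the 1-vinyl carbinol with 8-iodo-5,7-dimethoxycoumarin; the vinyl carbinol from a spiro-dioxolanone made by an exo- and face-selective Diels–Alder reaction of the coumarin diene with (S)-2-tert-butyl-5-methylene-1,3-dioxolan-4-one, which sets both precursor stereocentres with O cis to aryl.
4. Ring order: both coumarin rings come intact from 5,7-dimethoxycoumarin; the first carbocycle is made by Diels–Alder (step 6); the target cyclohexene is closed in step 11 by the [3,3] shift that opens the first one.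

Key step: step 11

Ar = 5,7-dimethoxy-2-oxo-2H-chromen-8-yl (coumarin bonded through C8).
Assumption: iodination of 5,7-dimethoxycoumarin is taken to go to C8, as halogenation of 5,7-dimethoxychromones does; any 6-iodo isomer is removed by crystallisation.

**Route**

Step 1
Reactants: 1 5,7-dimethoxycoumarin
Product: 2 8-iodo-5,7-dimethoxycoumarin
Conditions: N-iodosuccinimide (1.1 equiv), TFA (0.3 equiv), MeCN, 0 °C to rt
Reagents that add atoms: N-iodosuccinimide, O=C1CCC(=O)N1I
Why: Electrophilic aromatic iodination; C8 is activated by the 7-methoxy group (ortho), the 5-methoxy group (para) and the ring oxygen (ortho) and is less crowded than C6, which lies between two methoxy groups.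

Step 2
Reactants: 2 8-iodo-5,7-dimethoxycoumarin; 3 2-methylbut-3-en-2-ol
Product: 4 8-[(E)-3-hydroxy-3-methylbut-1-enyl]-5,7-dimethoxycoumarin
Conditions: Pd(OAc)2 (5 mol%), P(o-tol)3 (10 mol%), Et3N, DMF, 90 °C
Reagents that add atoms: none
Why: Mizoroki–Heck reaction; the arylpalladium species adds to the terminal alkene carbon and, since the carbinol carbon has no hydrogen, syn β-hydride elimination can only give the E-styryl carbinol.

Step 3
Reactants: 4 8-[(E)-3-hydroxy-3-methylbut-1-enyl]-5,7-dimethoxycoumarin
Product: 5 5,7-dimethoxy-8-[(E)-3-methylbuta-1,3-dienyl]coumarin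
Conditions: methyl N-(triethylammoniosulfonyl)carbamate (Burgess reagent), THF, 50 °C; used at once, stored cold with BHT
Reagents that add atoms: none
Why: Burgess dehydration; the tertiary allylic sulfamate eliminates readily and only a methyl hydrogen can be lost, so the isopropenyl group forms under neutral conditions without touching the E-alkene or the lactone.

Step 4
Reactants: 6 (S)-lactic acid; 7 pivalaldehyde
Product: 8 (2S,5S)-2-tert-butyl-5-methyl-1,3-dioxolan-4-one (cis)
Conditions: TsOH·H2O (cat.), H2SO4 (cat.), pentane, reflux, Dean–Stark; recrystallisation from Et2O/pentane at −78 °C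
Reagents that add atoms: none
Why: Acid-catalysed acetalisation with azeotropic removal of water favours the cis-dioxolanone, in which the lactic acid stereocentre fixes the acetal carbon as S; crystallisation removes the trans isomer.

Step 5
Reactants: 8 (2S,5S)-2-tert-butyl-5-methyl-1,3-dioxolan-4-one
Product: 10 (S)-2-tert-butyl-5-methylene-1,3-dioxolan-4-one, via bromide 9 (not isolated)
Conditions: N-bromosuccinimide, AIBN (cat.), cyclohexane, 80 °C; then Et3N, Et2O, 0 °C to rt; distilled
Reagents that add atoms: none
Why: Wohl–Ziegler radical bromination at the captodative C5–H, then E2 loss of HBr from the methyl group, gives the exocyclic alkene; the acetal stereocentre is untouched and now carries all the chirality.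

Step 6
Reactants: 5 5,7-dimethoxy-8-[(E)-3-methylbuta-1,3-dienyl]coumarin; 10 (S)-2-tert-butyl-5-methylene-1,3-dioxolan-4-one
Product: 11 (2S,5R,6R)-2-tert-butyl-6-Ar-8-methyl-1,3-dioxaspiro[4.5]dec-7-en-4-one (aryl cis to the spiro C–O bond, tert-butyl on the side away from the aryl methine)
Conditions: 10 (3 equiv), BHT (cat.), toluene, 95 °C, sealed tube
Reagents that add atoms: none
Why: Thermal Diels–Alder reaction; the 1-aryl-3-methyl diene and the captodative 1,1-disubstituted dienophile join in the "ortho/para" sense, the s-cis-locked methylene lactone reacts through the exo transition state (ring oxygen under the diene) so the spiro C–O bond should end cis to the aryl group, and the diene adds to the face away from the tert-butyl group, which sets the spiro carbon (R) and with it the aryl methine (R).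

Step 7
Reactants: 11 the spiro-dioxolanone
Product: 12 (1R,2R)-2-Ar-1-(hydroxymethyl)-4-methylcyclohex-3-en-1-ol (aryl cis to the tertiary OH)
Conditions: NaBH4 (4 equiv), THF/EtOH 4:1, 0 °C to rt; aq. NH4Cl, then 1 M HCl wash
Reagents that add atoms: none
Why: Borohydride reduction; the acylal-type lactone carbonyl is far more electrophilic than the donor-substituted conjugated coumarin lactone, the hemiacetal collapses after the first hydride with loss of pivalaldehyde, and the α-hydroxy aldehyde is reduced on to the diol with both stereocentres untouched.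

Step 8
Reactants: 12 the diol
Product: 13 (1R,2R)-2-Ar-1-hydroxy-4-methylcyclohex-3-ene-1-carbaldehyde
Conditions: SO3·pyridine (3 equiv), DMSO, iPr2NEt, CH2Cl2, 0 °C; used crude
Reagents that add atoms: none
Why: Parikh–Doering oxidation; activated DMSO oxidises only the primary alcohol (the tertiary one has no carbinol hydrogen), and the α-carbon is quaternary so nothing can epimerise.

Step 9
Reactants: 13 the α-hydroxy aldehyde
Product: 14 (1S,2R)-2-Ar-1-ethenyl-4-methylcyclohex-3-en-1-ol
Conditions: Ph3PCH3Br (3.2 equiv), KN(SiMe3)2 (3.0 equiv), THF, −78 to 0 °C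
Reagents that add atoms: methyltriphenylphosphonium bromide, C[P+](c1ccccc1)(c1ccccc1)c1ccccc1.[Br-]
Why: Wittig methylenation; the non-stabilised ylide attacks the aldehyde far faster than the lactones at low temperature, the excess covers the free tertiary hydroxyl, and the cold addition forestalls α-ketol rearrangement.

Step 10
Reactants: 14 the vinyl carbinol; 2 8-iodo-5,7-dimethoxycoumarin
Product: 15 (1S,2R)-2-Ar-1-[(E)-2-Ar-ethenyl]-4-methylcyclohex-3-en-1-ol (aryl on C2 cis to OH, trans to the styryl group)
Conditions: Pd(OAc)2 (10 mol%), P(o-tol)3 (20 mol%), Et3N, DMF, 90 °C; chromatography on Et3N-washed silica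
Reagents that add atoms: none
Why: Mizoroki–Heck reaction as in step 2; arylpalladium adds to the unsubstituted terminus of the vinyl carbinol and β-hydride elimination away from the hydrogen-free carbinol carbon gives only the E-styryl group, the trisubstituted ring alkene being inert.

Step 11
Reactants: 15 the styryl cyclohexenol
Product: 18 (3R,4R)-3-Ar-4-[(Z)-2-Ar-ethenyl]-4-methylcyclohex-1-en-1-yl trifluoromethanesulfonate, via potassium alkoxide 16 (not isolated), via potassium enolate 17 (not isolated)
Conditions: KN(SiMe3)2 (1.1 equiv), 18-crown-6 (1.5 equiv), THF, −78 to 25 °C (50 °C if conversion stalls); then PhNTf2 (1.5 equiv), −78 to 0 °C; aq. NH4Cl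
Reagents that add atoms: N-phenylbis(trifluoromethanesulfonimide), O=S(=O)(N(c1ccccc1)S(=O)(=O)C(F)(F)F)C(F)(F)F
Why: Proposed new method: KN(SiMe3)2/18-crown-6 gives the ion-separated potassium alkoxide 16, whose oxyanion weakens the adjacent ring bond C1–C2 (carbinol carbon to aryl methine); a concerted [3,3] shift (anionic oxy-Cope rearrangement) breaks that bond while the styryl β-carbon bonds to ring C4, giving cyclohexenolate 17, which PhNTf2 sulfonylates on oxygen in the same flask. The closest known reaction type is the potassium-alkoxide oxy-Cope rearrangement of 2-vinylbicyclo[2.2.2]oct-5-en-2-ols, which runs through the same boat; an unbridged 1-alkenylcyclohex-3-en-1-ol with an aryl-bearing migrating terminus and two lactones has not been put through it, hence the label. The new six-membered ring (Cβ, Cα, C1, C6, C5, C4) closes by the sigmatropic Cβ–C4 σ-bond formation itself, suprafacial on both allyl units, in a boat enforced by the C5–C6 bridge between the termini (a bicyclo[2.2.2]octadiene-like array). The quaternary centre is controlled by the carbinol configuration, because the pseudo-axial styryl group can reach C4 only on its own face of the ring alkene, and the aryl methine by the E geometry of the styryl group within that array, so both new centres descend from the stereocentres set in step 6. The step needs Z geometry in the released styryl group, secured by the aryl on C2 being cis to the oxygen and therefore in the flagpole position of the reacting boat, and a single enolate regioisomer, which the mechanism guarantees (C1=Cα only). Chemoselectivity towards the coumarins rests on the hindered tertiary alkoxide and on trapping the enolate cold.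

Step 12
Reactants: 18 the enol triflate
Product: 19 8-[(1R,6R)-6-[(Z)-2-Ar-ethenyl]-3,6-dimethylcyclohex-2-en-1-yl]-5,7-dimethoxycoumarin (CNP0164660.3)
Conditions: MeB(OH)2 (3 equiv), Pd(PPh3)4 (10 mol%), K3PO4 (3 equiv), 1,4-dioxane, 80 °C
Reagents that add atoms: methylboronic acid, CB(O)O
Why: Suzuki–Miyaura coupling; zerovalent palladium inserts into the alkenyl C–OTf bond, methyl is transferred from boron and reductive elimination places the methyl-bearing alkene exactly where the enolate was, leaving the stereocentres and the Z-alkene alone.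

**Compound list**

1 | 5,7-dimethoxycoumarin (5,7-dimethoxy-2H-chromen-2-one) | COc1cc(OC)c2ccc(=O)oc2c1 | starting material
2 | 8-iodo-5,7-dimethoxycoumarin | COc1cc(OC)c2ccc(=O)oc2c1I | intermediate
3 | 2-methylbut-3-en-2-ol | CC(C)(O)C=C | starting material
4 | 8-[(E)-3-hydroxy-3-methylbut-1-enyl]-5,7-dimethoxycoumarin | COc1cc(OC)c2ccc(=O)oc2c1/C=C/C(C)(C)O | intermediate
5 | 5,7-dimethoxy-8-[(E)-3-methylbuta-1,3-dienyl]coumarin | COc1cc(OC)c2ccc(=O)oc2c1/C=C/C(C)=C | intermediate
6 | (S)-lactic acid | C[C@H](O)C(=O)O | starting material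
7 | pivalaldehyde (2,2-dimethylpropanal) | CC(C)(C)C=O | starting material
8 | (2S,5S)-2-tert-butyl-5-methyl-1,3-dioxolan-4-one | C[C@@H]1O[C@H](C(C)(C)C)OC1=O | intermediate
9 | (2R,5R)-5-bromo-2-tert-butyl-5-methyl-1,3-dioxolan-4-one (Br trans to tert-butyl) | C[C@]1(Br)O[C@H](C(C)(C)C)OC1=O | intermediate
10 | (S)-2-tert-butyl-5-methylene-1,3-dioxolan-4-one | C=C1O[C@H](C(C)(C)C)OC1=O | intermediate
11 | (2S,5R,6R)-2-tert-butyl-6-Ar-8-methyl-1,3-dioxaspiro[4.5]dec-7-en-4-one | O=C1O[C@@H](C(C)(C)C)O[C@@]12CCC(C)=C[C@@H]2c1c(OC)cc(OC)c2ccc(=O)oc12 | intermediate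
12 | (1R,2R)-2-Ar-1-(hydroxymethyl)-4-methylcyclohex-3-en-1-ol | O[C@]1(CO)CCC(C)=C[C@@H]1c1c(OC)cc(OC)c2ccc(=O)oc12 | intermediate
13 | (1R,2R)-2-Ar-1-hydroxy-4-methylcyclohex-3-ene-1-carbaldehyde | O[C@]1(C=O)CCC(C)=C[C@@H]1c1c(OC)cc(OC)c2ccc(=O)oc12 | intermediate
14 | (1S,2R)-2-Ar-1-ethenyl-4-methylcyclohex-3-en-1-ol | O[C@]1(C=C)CCC(C)=C[C@@H]1c1c(OC)cc(OC)c2ccc(=O)oc12 | intermediate
15 | (1S,2R)-2-Ar-1-[(E)-2-Ar-ethenyl]-4-methylcyclohex-3-en-1-ol | O[C@]1(/C=C/c2c(OC)cc(OC)c3ccc(=O)oc23)CCC(C)=C[C@@H]1c1c(OC)cc(OC)c2ccc(=O)oc12 | intermediate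
16 | potassium alkoxide of 15 | [K+].[O-][C@]1(/C=C/c2c(OC)cc(OC)c3ccc(=O)oc23)CCC(C)=C[C@@H]1c1c(OC)cc(OC)c2ccc(=O)oc12 | intermediate
17 | potassium (3R,4R)-3-Ar-4-[(Z)-2-Ar-ethenyl]-4-methylcyclohex-1-en-1-olate | COc1cc(OC)c2ccc(=O)oc2c1/C=C\[C@@]1(C)CCC([O-])=C[C@H]1c1c(OC)cc(OC)c2ccc(=O)oc12.[K+] | intermediate
18 | (3R,4R)-3-Ar-4-[(Z)-2-Ar-ethenyl]-4-methylcyclohex-1-en-1-yl trifluoromethanesulfonate | COc1cc(OC)c2ccc(=O)oc2c1/C=C\[C@@]1(C)CCC(OS(=O)(=O)C(F)(F)F)=C[C@H]1c1c(OC)cc(OC)c2ccc(=O)oc12 | intermediate
19 | 8-[(1R,6R)-6-[(Z)-2-Ar-ethenyl]-3,6-dimethylcyclohex-2-en-1-yl]-5,7-dimethoxycoumarin | COc1cc(OC)c2ccc(=O)oc2c1/C=C\[C@@]1(C)CCC(C)=C[C@H]1c1c(OC)cc(OC)c2ccc(=O)oc12 | target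

**Step count and risks**

Total step count: 12. Longest linear sequence: 10 steps (1–3, then 6–12, from 5,7-dimethoxycoumarin); steps 4–5 form the side branch, and iodide 2 is used twice.

Steps most likely to fail:

1. Step 11. Instead of the concerted boat shift, the alkoxide may fragment: heterolysis of C1–C2 to an enone and an aryl-allyl anion that recloses without memory of geometry (E-styryl product or the [1,3] ring-expanded ketone), or alkoxide-driven cycloreversion back to diene 5. The alkoxide or enolate may also open a lactone. The fallback uses known chemistry and sets out from diene 5. An enantioselective Diels–Alder reaction with methacrolein, catalysed at −78 °C in CH2Cl2 by the triflimide salt of a diphenylprolinol-derived B-(o-tolyl)oxazaborolidine (the enantiomer that delivers the stated adduct), should give the endo adduct (1S,2S)-2-Ar-1,4-dimethylcyclohex-3-ene-1-carbaldehyde F1, formyl cis to aryl. Ohira–Bestmann homologation (dimethyl (1-diazo-2-oxopropyl)phosphonate, K2CO3, MeOH) would give 8-[(1R,6S)-6-ethynyl-3,6-dimethylcyclohex-2-en-1-yl]-5,7-dimethoxycoumarin F2. Sonogashira coupling with iodide 2 (Pd(PPh3)2Cl2, CuI, Et3N, DMF) would give the aryl alkyne 8-[(1R,6S)-6-(2-Ar-ethynyl)-3,6-dimethylcyclohex-2-en-1-yl]-5,7-dimethoxycoumarin F3. Semi-hydrogenation over Pd/CaCO3 poisoned with Pb(OAc)2 (quinoline, H2, EtOAc) would give the Z-alkene, so this path comes back to the route at target 19.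

2. Step 6. The hindered diene may add so slowly that self-dimerisation of 5 or decomposition of the acetal dienophile takes over, and any loss of exo selectivity puts the aryl trans to oxygen. The fallback sets out from diene 5 and replaces auxiliary control by catalyst control at low temperature. A Diels–Alder reaction with 2-bromoacrolein under the same chiral oxazaborolidinium triflimide at −78 °C should give the endo adduct (1S,2R)-1-bromo-2-Ar-4-methylcyclohex-3-ene-1-carbaldehyde F4 (formyl cis to aryl, bromine trans). NaOMe in MeOH would convert it through the methoxy-epoxide, with inversion at the bromide carbon, into (1R,2R)-2-Ar-1-(dimethoxymethyl)-4-methylcyclohex-3-en-1-ol F5, hydroxyl now cis to aryl. Mild aqueous acid (PPTS, acetone/H2O) would free the aldehyde, so this path comes back to the route at 13.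

3. Step 7. Chemoselectivity may be lost: hydride may be delivered to the coumarin lactone or its C3=C4 bond, or the reduction may stall at the hydroxy ester after ethanolysis of the dioxolanone. The fallback sets out from 11 and avoids hydride reagents. Thiolysis with EtSH/NaSEt (THF, 0 °C) would open the activated lactone, with loss of pivalaldehyde, to S-ethyl (1R,2R)-2-Ar-1-hydroxy-4-methylcyclohex-3-ene-1-carbothioate F6. Fukuyama reduction (Et3SiH, Pd/C, acetone, rt) would give the aldehyde directly, so this path comes back to the route at 13 and bypasses step 8.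

**Further compounds**

F1 | step 11 | (1S,2S)-2-Ar-1,4-dimethylcyclohex-3-ene-1-carbaldehyde | O=C[C@@]1(C)CCC(C)=C[C@H]1c1c(OC)cc(OC)c2ccc(=O)oc12
F2 | step 11 | 8-[(1R,6S)-6-ethynyl-3,6-dimethylcyclohex-2-en-1-yl]-5,7-dimethoxycoumarin | C#C[C@@]1(C)CCC(C)=C[C@H]1c1c(OC)cc(OC)c2ccc(=O)oc12
F3 | step 11 | 8-[(1R,6S)-6-(2-Ar-ethynyl)-3,6-dimethylcyclohex-2-en-1-yl]-5,7-dimethoxycoumarin | COc1cc(OC)c2ccc(=O)oc2c1C#C[C@@]1(C)CCC(C)=C[C@H]1c1c(OC)cc(OC)c2ccc(=O)oc12
F4 | step 6 | (1S,2R)-1-bromo-2-Ar-4-methylcyclohex-3-ene-1-carbaldehyde | Br[C@@]1(C=O)CCC(C)=C[C@@H]1c1c(OC)cc(OC)c2ccc(=O)oc12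
F5 | step 6 | (1R,2R)-2-Ar-1-(dimethoxymethyl)-4-methylcyclohex-3-en-1-ol | O[C@]1(C(OC)OC)CCC(C)=C[C@@H]1c1c(OC)cc(OC)c2ccc(=O)oc12
F6 | step 7 | S-ethyl (1R,2R)-2-Ar-1-hydroxy-4-methylcyclohex-3-ene-1-carbothioate | O[C@]1(C(=O)SCC)CCC(C)=C[C@@H]1c1c(OC)cc(OC)c2ccc(=O)oc12
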